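Minutes. Slowness opened the meeting: from 130 s to 190 s the elm reading of G rose by 2.40 mM, yet at 190 s G stood at 49.0 % of the Z charged in the elm run and 27.9 % in the ash run.

| flask | Z | time |
|---|---|---|
| elm | 120 mM |  |
| ash | 360 mM |  |
| birch | 48.0 mM | 190 s |

| run | time / s | [G] / mM |
|---|---|---|
| elm run | 14 | 21.0 |
| elm run | 44 | 40.8 |
| elm run | 84 | 51.5 |
| elm run | 130 | 56.4 |
| elm run | 190 | 58.8 |
| ash run | 14 | 46.7 |
| ash run | 44 | 77.1 |
| ash run | 84 | 90.7 |
| ash run | 130 | 97.4 |
| ash run | 190 | 100.4 |

(standard deviation of a reading: 0.4 mM)

- the exponent of [Z] in the starting rate at the charge of the elm run (at the point where two percent of the Z have become G) (one fixed amount of G, the same in the runs compared)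
- G in the birch run at 190 s, as a share of the Z charged

- Overall: Z -> G.
- Constant volume, constant temperature.
- An order is taken over about fifteen percent of the charge, up and down.

Ines argued for two competing steps: one makes G, first order in Z with constant k, and a side step consumes two Z with constant m and makes no G. I turned both into times at the charge, 1/k and 1/(2m[Z]). I carried one quantity, by trial C = 48.0 mM: the crossover charge, the [Z] at which those two times match.

With a = charge/C and the clock f = 1 − exp(−kt), the same in each flask at one time, integration gives the share of the charge in G, the yield Y = ln(1 + a·f)/a.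

Tomas objected that C was tried, not measured, so we tested it. The elm reading at 190 s gives f = 0.962. That f predicts 101 mM for the ash run, against a reading of 100.4 mM, with a scatter of 0.4 mM.

I therefore committed to an exponent of one and, with a equal to one in birch, to 67.4 %.

The forecast, which differs from my reckoning, gave 0.85 and 60 %, reading the stall as “an agent that dies, and dies faster at high Z”.

The flask gives 67.3 % and an exponent of 1.0, and the ash rate over the elm rate at equal G is 3.0.

    Z → G (0.01660 s⁻¹)
    2 Z → L (0.1860 M⁻¹ s⁻¹)
    Z → G (0.001020 s⁻¹)

Now put C to work on the ash run, where a is 7.50. Reaching a quarter of the charge in G needs f = 0.736. The elm reading at 190 s gives k = 0.01717 s⁻¹, so that takes 77.6 s, and the ash run reaches a quarter of its charge in G at 78.3 s.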